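**Retrosynthetic overview**

1. Target 31 comes from the trans-fused diketone 19 by C1 methylenation and two acylations: angelic acid 22 at C7–OH, then epoxy acid 29 at C3–OH.
2. Structural feature: C5 and C9 are joined twice, through C6–C7–C8 (ring B) and through C1–C2–C3–C4 (ring A). The bicycle is therefore a cyclononane with one transannular C5–C9 bond between the α-carbon of a C1 ketone and the β-carbon of a C5=C6 enone. Diketone 19 comes from cyclopentanol 14 by anionic oxy-Cope shift (C7–C8 made, C1–C5 broken) followed by transannular Michael addition (C5–C9 made), so rings A and B form together in one step.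
3. Cyclopentanol 14 comes from the alkoxymethylene lactone 12 and MeLi, which unveils the acetyl group and the free C1–OH together. Lactone 12 comes from lactone 10 by formylation and O-benzylation.
4. Lactone 10 comes from enone 1 by three-component coupling (isopropyl at C4, CH2CO2Me at C5), vinyl addition at C1 with lactonisation, and oxidation–reduction inversion at C3.
5. Epoxy acid 29 comes from angelic acid 22 by reduction, Sharpless epoxidation and oxidation.

Key step: step 9

Numbering and descriptors: the target numbering (C1 methylidene carbon, C2, C3 O-bearing, C4 isopropyl-bearing, C5, C6 acetyl-bearing, C7 O-bearing, C8, C9) is used for every intermediate. α is the face of H5 and of the C4 isopropyl group, β the opposite face. Absolute configurations are those of the SMILES.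

Assumption: ketone 19, like hexahydroindan-4-ones without an angular substituent, is taken to prefer the trans ring fusion at equilibrium.

**Route**

Step 1
Reactants: 1 (S)-4-(tert-butyldimethylsilyloxy)cyclopent-2-en-1-one; 2 methyl bromoacetate
Product: 4 methyl 2-[3β-(tert-butyldimethylsilyloxy)-4α-isopropyl-1-oxocyclopentan-5β-yl]acetate, via lithium enolate 3 (not isolated)
Conditions: i-PrLi, Me2Zn, THF, −78 °C; 1; then 2, HMPA, −78 → −40 °C
Reagents that add atoms: isopropyllithium, CC(C)[Li]
Why: Noyori-type three-component coupling (conjugate addition of a mixed lithium zincate, then enolate alkylation): isopropyl should add to C4 anti to the C3 silyloxy group, and the regiodefined enolate 3 should be alkylated at C5 anti to the new isopropyl group, the fast α-bromo ester outrunning enolate equilibration and loss of silyloxide.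

Step 2
Reactants: 4 methyl 2-[3β-(tert-butyldimethylsilyloxy)-4α-isopropyl-1-oxocyclopentan-5β-yl]acetate
Product: 6 cis-fused γ-lactone of 1α-vinyl-3β-(tert-butyldimethylsilyloxy)-4α-isopropyl-5β-(carboxymethyl)cyclopentan-1β-ol, via bromomagnesium alkoxide 5 (not isolated)
Conditions: CH2=CHMgBr, CeCl3, THF, −78 °C → rt; H2O
Reagents that add atoms: vinylmagnesium bromide, C=C[Mg]Br
Why: CeCl3-promoted Grignard 1,2-addition (enolisation suppressed, ester untouched at low temperature) should occur on the α face, anti to the C5 side chain and the C3 silyloxy group, setting C1 (vinyl α, O β); only this alkoxide is cis to CH2CO2Me and lactonises, which also separates it from any C1 epimer.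

Step 3
Reactants: 6 3β-silyloxy lactone
Product: 7 3β-hydroxy lactone (6 without the silyl group)
Conditions: Bu4NF, AcOH, THF, 0 °C → rt
Reagents that add atoms: none
Why: Fluoride desilylation; the acetic acid buffer keeps the alkoxide concentration low so that the lactone acyl group does not migrate to the cis C3 oxygen.

Step 4
Reactants: 7 3β-hydroxy lactone
Product: 8 3-oxo lactone
Conditions: Dess–Martin periodinane, CH2Cl2, 0 °C → rt
Reagents that add atoms: none
Why: Dess–Martin oxidation of the secondary alcohol under near-neutral conditions, which should spare the β-acyloxy ketone and the C4 stereocenter (already trans to C5).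

Step 5
Reactants: 8 3-oxo lactone
Product: 9 3α-hydroxy lactone (C3 epimer of 7)
Conditions: LiBH(s-Bu)3, THF, −78 °C; H2O
Reagents that add atoms: none
Why: Bulky borohydride reduction: hydride should approach C3 from the β face, away from the adjacent α-isopropyl and the angular α-vinyl group, giving the 3α-alcohol cis to isopropyl (net inversion at C3); the lactone is not reduced at −78 °C.

Step 6
Reactants: 9 3α-hydroxy lactone
Product: 10 3α-(tert-butyldimethylsilyloxy) lactone (C3 epimer of 6)
Conditions: t-BuMe2SiOTf, 2,6-lutidine, CH2Cl2, −78 → 0 °C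
Reagents that add atoms: tert-butyldimethylsilyl trifluoromethanesulfonate, CC(C)(C)[Si](C)(C)OS(=O)(=O)C(F)(F)F
Why: Silylation of a hindered secondary alcohol with a silyl triflate and a non-nucleophilic base; no stereocenter is touched.

Step 7
Reactants: 10 3α-(tert-butyldimethylsilyloxy) lactone
Product: 12 (E)-6-[(4-methoxybenzyloxy)methylidene] lactone (ether oxygen syn to C5), via sodium enolate 11 (not isolated)
Conditions: NaH, HCO2Et, THF, 0 °C → rt; then 4-MeOC6H4CH2Cl, DMF, 0 °C → rt
Reagents that add atoms: ethyl formate, CCOC=O; 4-methoxybenzyl chloride, COc1ccc(CCl)cc1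
Why: Claisen formylation at C6, the only enolisable position of the lactone, then O-alkylation of the formyl enolate in a dipolar aprotic solvent; the (E)-alkoxymethylidene lactone (oxygen anti to the lactone carbonyl) is expected to be favoured, as in β-alkoxyacrylate syntheses, and is purified from any (Z) isomer.

Step 8
Reactants: 12 (E)-6-[(4-methoxybenzyloxy)methylidene] lactone
Product: 14 1α-vinyl-3α-(tert-butyldimethylsilyloxy)-4α-isopropyl-5β-[(E)-1-(4-methoxybenzyloxy)-3-oxobut-1-en-2-yl]cyclopentan-1β-ol, via lithium lactolate 13 (not isolated)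
Conditions: MeLi (1.05 equiv), THF, −78 °C; H2O/THF, −78 °C
Reagents that add atoms: methyllithium, [Li]C
Why: Mono-addition of an organolithium to a lactone: lactolate 13 should persist at −78 °C and open on work-up to the methyl ketone and the free tertiary C1–OH, the resulting vinylogous ester being deactivated toward a second addition; the enol ether geometry is retained.

Step 9
Reactants: 14 1α-vinyl-3α-(tert-butyldimethylsilyloxy)-4α-isopropyl-5β-[(E)-1-(4-methoxybenzyloxy)-3-oxobut-1-en-2-yl]cyclopentan-1β-ol
Product: 19 trans-fused (5αH,9βH) 6α-acetyl-4α-isopropyl-7α-(4-methoxybenzyloxy)-3α-(tert-butyldimethylsilyloxy)bicyclo[4.3.0]nonan-1-one (target numbering), via potassium alkoxide 15 (not isolated), via cyclononadienolate 16 (not isolated), via cis-fused enolate 17 (not isolated), via cis-fused diketone 18 (not isolated)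
Conditions: KN(SiMe3)2 (1.05 equiv), 18-crown-6, THF, −78 → 0 °C; AcOH, −78 °C; then DBU (0.2 equiv), PhMe, rt
Reagents that add atoms: none
Why: Proposed new method: the potassium alkoxide 15, in which the C1 vinyl and C5 alkenyl groups are trans, should undergo a chair anionic oxy-Cope shift (C7–C8 formed, C1–C5 broken) to the doubly trans cyclononadienolate 16, whose enolate carbon C9 then adds across the ring to C5 of the acetyl-activated C5=C6 bond (C5–C9 formed) to give enolate 17; cold protonation gives 18 and catalytic DBU equilibrates it to 19. The closest known chemistry is the anionic oxy-Cope ring expansion of 1,2-divinylcycloalkanols followed by transannular aldol or ene closure, together with transannular Michael additions in medium rings; the sequence has not been shown on a push-pull enol ether enone. Ring A closes in the 6-(enolendo)-exo-trig mode and ring B, counted from the acceptor, in the 5-endo-trig mode, which is tolerable here only because the twisted trans C5=C6 bond of the nine-membered ring turns its C5 lobe toward C9, as in transannular closures of cyclonona-1,5-dienes to hydrindanes. C7 is set by chirality transfer from C5 through the chair in which the ring bonds are equatorial and the (E)-enol ether oxygen is axial; C5 is re-formed on the face that C1 has just left, before the planar-chiral ring can flip, which gives the cis-fused adduct first; C9 is then corrected through the C1 enolate to the trans fusion with equatorial isopropyl; C6 settles with the acetyl group trans to the C4 branch, the same isomer that protonation anti to the C7 ether gives. The step needs the [3,3] shift to outrun 5-endo attack of the alkoxide oxygen on C7 and needs enolate 17 to keep its β-ether: one equivalent of a soluble base (so that the acetyl methyl is not enolised irreversibly), the poor leaving group ability of the benzyl oxide and the quench at −78 °C are meant to secure this.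

Step 10
Reactants: 19 trans-fused diketone
Product: 20 1-methylidene analogue of 19 (C6 acetyl retained)
Conditions: Ph3PCH3Br, KN(SiMe3)2, THF, 0 °C; then 19 (1.05 equiv of ylide), −78 → 0 °C
Reagents that add atoms: methyltriphenylphosphonium bromide, C[P+](c1ccccc1)(c1ccccc1)c1ccccc1.[Br-]
Why: Wittig methylenation: the C1 cyclohexanone carbonyl should react ahead of the acetyl group, which is flanked by the C5 and C7 methines and the C4 isopropyl group (the same preference as for the ring ketone over the side-chain acetyl in steroidal 3,20-diones); no stereocenter is formed, and C9 and C6 are already in their equilibrium configurations.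

Step 11
Reactants: 20 1-methylidene 7α-(4-methoxybenzyl) ether
Product: 21 7α-alcohol
Conditions: DDQ, CH2Cl2/pH 7 buffer, 0 °C
Reagents that add atoms: none
Why: Oxidative cleavage of the 4-methoxybenzyl ether by DDQ; the silyl ether, the 1,1-disubstituted alkene and the ketone are inert and C7 is untouched.

Step 12
Reactants: 21 7α-alcohol; 22 angelic acid
Product: 24 7α-angelate, via mixed anhydride 23 (not isolated)
Conditions: 22, 2,4,6-Cl3C6H2COCl, Et3N, PhMe, rt; then 21, PhMe, 70 °C
Reagents that add atoms: none
Why: Yamaguchi esterification through the preformed mixed anhydride without DMAP, the protocol known to transfer the angeloyl group to secondary alcohols without Z to E isomerisation; the medium stays close to neutral, which should limit β-elimination, and C7 is acylated with retention.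

Step 13
Reactants: 24 7α-angelate
Product: 25 3α-alcohol
Conditions: HF·pyridine, pyridine, THF, 0 °C → rt
Reagents that add atoms: none
Why: Acidic fluoride desilylation, chosen over basic fluoride so that the β-acyloxy ketone does not eliminate and the angelate does not isomerise.

Step 14
Reactants: 22 angelic acid
Product: 26 (Z)-2-methylbut-2-en-1-ol
Conditions: LiAlH4, Et2O, 0 °C; H2O
Reagents that add atoms: none
Why: Hydride reduction of the carboxylic acid to the allylic alcohol; the trisubstituted (Z) double bond is not reduced or isomerised.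

Step 15
Reactants: 26 (Z)-2-methylbut-2-en-1-ol
Product: 27 [(2R,3S)-2,3-dimethyloxiran-2-yl]methanol
Conditions: Ti(OiPr)4 (10 mol %), D-(−)-diethyl tartrate (12 mol %), t-BuOOH, 4 Å molecular sieves, CH2Cl2, −20 °C
Reagents that add atoms: tert-butyl hydroperoxide, CC(C)(C)OO
Why: Sharpless asymmetric epoxidation: the D-(−)-tartrate catalyst should deliver oxygen to the face that gives the 2R epoxy alcohol (L-(+)-tartrate gives 2S with 2-alken-1-ols), and syn addition keeps CH2OH and the C3 methyl cis.

Step 16
Reactants: 27 [(2R,3S)-2,3-dimethyloxiran-2-yl]methanol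
Product: 29 (2S,3S)-2,3-dimethyloxirane-2-carboxylic acid, via epoxy aldehyde 28 (not isolated)
Conditions: RuCl3 (2 mol %), NaIO4, CCl4/MeCN/H2O, rt
Reagents that add atoms: sodium periodate, [Na+].[O-]I(=O)(=O)=O
Why: Ruthenium-catalysed periodate oxidation (Sharpless conditions) of an epoxy alcohol to the glycidic acid; the epoxide centers are untouched (the descriptor at C2 changes only through priorities).

Step 17
Reactants: 25 3α-alcohol; 29 (2S,3S)-2,3-dimethyloxirane-2-carboxylic acid
Product: 31 target CNP0300602.1, via mixed anhydride 30 (not isolated)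
Conditions: 29, 2,4,6-Cl3C6H2COCl, Et3N, PhMe, rt; then 25, DMAP, PhMe, rt
Reagents that add atoms: none
Why: Yamaguchi esterification of the axial C3–OH with the DMAP-activated mixed anhydride at room temperature; C3 and both epoxide centers are retained, and the mild conditions should spare the β-acyloxy ketone.

**Compound list**

1 | (S)-4-(tert-butyldimethylsilyloxy)cyclopent-2-en-1-one | O=C1C[C@H](O[Si](C)(C)C(C)(C)C)C=C1 | starting material
2 | methyl bromoacetate | COC(=O)CBr | starting material
3 | lithium enolate (C1–O−, C1=C5; dimethylzinc-complexed) of 4α-isopropyl-3β-(tert-butyldimethylsilyloxy)cyclopentanone | [Li+].[O-]C1=C[C@H](C(C)C)[C@@H](O[Si](C)(C)C(C)(C)C)C1 | intermediate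
4 | methyl 2-[3β-(tert-butyldimethylsilyloxy)-4α-isopropyl-1-oxocyclopentan-5β-yl]acetate (3,4-trans, 4,5-trans) | O=C1C[C@H](O[Si](C)(C)C(C)(C)C)[C@@H](C(C)C)[C@@H]1CC(=O)OC | intermediate
5 | bromomagnesium 1β-alkoxide of the 1α-vinyl adduct of 4 | C=C[C@@]1([O-])C[C@H](O[Si](C)(C)C(C)(C)C)[C@@H](C(C)C)[C@@H]1CC(=O)OC.[Mg+2].[Br-] | intermediate
6 | cis-fused γ-lactone (O–C1 and CH2–C5 both β), 1α-vinyl, 3β-(tert-butyldimethylsilyloxy), 4α-isopropyl | C=C[C@@]12C[C@H](O[Si](C)(C)C(C)(C)C)[C@@H](C(C)C)[C@@H]1CC(=O)O2 | intermediate
7 | 3β-hydroxy lactone | C=C[C@@]12C[C@H](O)[C@@H](C(C)C)[C@@H]1CC(=O)O2 | intermediate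
8 | 3-oxo lactone | C=C[C@@]12CC(=O)[C@@H](C(C)C)[C@@H]1CC(=O)O2 | intermediate
9 | 3α-hydroxy lactone (hydroxyl cis to isopropyl) | C=C[C@@]12C[C@@H](O)[C@@H](C(C)C)[C@@H]1CC(=O)O2 | intermediate
10 | 3α-(tert-butyldimethylsilyloxy) lactone | C=C[C@@]12C[C@@H](O[Si](C)(C)C(C)(C)C)[C@@H](C(C)C)[C@@H]1CC(=O)O2 | intermediate
11 | sodium enolate of the 6-formyl lactone (enolate geometry open) | C=C[C@@]12C[C@@H](O[Si](C)(C)C(C)(C)C)[C@@H](C(C)C)[C@@H]1C(=C[O-])C(=O)O2.[Na+] | intermediate
12 | (E)-6-[(4-methoxybenzyloxy)methylidene] lactone (ether oxygen syn to C5) | C=C[C@@]12C[C@@H](O[Si](C)(C)C(C)(C)C)[C@@H](C(C)C)[C@@H]1/C(=C\OCc3ccc(OC)cc3)C(=O)O2 | intermediate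
13 | lithium lactolate from methyl addition to 12 (lactol carbon configuration open) | C=C[C@@]12C[C@@H](O[Si](C)(C)C(C)(C)C)[C@@H](C(C)C)[C@@H]1/C(=C\OCc3ccc(OC)cc3)C(C)([O-])O2.[Li+] | intermediate
14 | 1α-vinyl-3α-(tert-butyldimethylsilyloxy)-4α-isopropyl-5β-[(E)-1-(4-methoxybenzyloxy)-3-oxobut-1-en-2-yl]cyclopentan-1β-ol | C=C[C@@]1(O)C[C@@H](O[Si](C)(C)C(C)(C)C)[C@@H](C(C)C)[C@@H]1/C(C(C)=O)=C\OCc2ccc(OC)cc2 | intermediate
15 | potassium alkoxide of 14 | C=C[C@@]1([O-])C[C@@H](O[Si](C)(C)C(C)(C)C)[C@@H](C(C)C)[C@@H]1/C(C(C)=O)=C\OCc2ccc(OC)cc2.[K+] | intermediate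
16 | potassium cyclonona-1(9),5-dien-1-olate, both ring double bonds trans within the ring; 6-acetyl, 7-(4-methoxybenzyloxy), 4-isopropyl, 3-(tert-butyldimethylsilyloxy) | [K+].[O-]/C1=C\C[C@H](OCc2ccc(OC)cc2)/C(C(C)=O)=C/[C@H](C(C)C)[C@H](O[Si](C)(C)C(C)(C)C)C1 | intermediate
17 | cis-fused (5αH,9αH) Michael adduct as the potassium enolate of the C6 acetyl group | O=C1C[C@@H](O[Si](C)(C)C(C)(C)C)[C@@H](C(C)C)[C@@H]2C(=C(C)[O-])[C@@H](OCc3ccc(OC)cc3)C[C@H]12.[K+] | intermediate
18 | cis-fused (5αH,9αH) diketone, C9 epimer of 19 (C6 not yet settled) | O=C1C[C@@H](O[Si](C)(C)C(C)(C)C)[C@@H](C(C)C)[C@@H]2C(C(C)=O)[C@@H](OCc3ccc(OC)cc3)C[C@H]12 | intermediate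
19 | trans-fused (5αH,9βH) 6α-acetyl-4α-isopropyl-7α-(4-methoxybenzyloxy)-3α-(tert-butyldimethylsilyloxy)bicyclo[4.3.0]nonan-1-one | O=C1C[C@@H](O[Si](C)(C)C(C)(C)C)[C@@H](C(C)C)[C@@H]2[C@@H](C(C)=O)[C@@H](OCc3ccc(OC)cc3)C[C@@H]12 | intermediate
20 | 1-methylidene analogue of 19 | C=C1C[C@@H](O[Si](C)(C)C(C)(C)C)[C@@H](C(C)C)[C@@H]2[C@@H](C(C)=O)[C@@H](OCc3ccc(OC)cc3)C[C@@H]12 | intermediate
21 | 7α-alcohol (1-methylidene, 3α-silyloxy, 6α-acetyl) | C=C1C[C@@H](O[Si](C)(C)C(C)(C)C)[C@@H](C(C)C)[C@@H]2[C@@H](C(C)=O)[C@@H](O)C[C@@H]12 | intermediate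
22 | angelic acid, (Z)-2-methylbut-2-enoic acid | C/C=C(/C)C(=O)O | starting material
23 | angelic 2,4,6-trichlorobenzoic anhydride | C/C=C(/C)C(=O)OC(=O)c1c(Cl)cc(Cl)cc1Cl | intermediate
24 | 7α-angelate (3α-silyloxy) | C=C1C[C@@H](O[Si](C)(C)C(C)(C)C)[C@@H](C(C)C)[C@@H]2[C@@H](C(C)=O)[C@@H](OC(=O)/C(C)=C\C)C[C@@H]12 | intermediate
25 | 3α-alcohol (7α-angelate) | C=C1C[C@@H](O)[C@@H](C(C)C)[C@@H]2[C@@H](C(C)=O)[C@@H](OC(=O)/C(C)=C\C)C[C@@H]12 | intermediate
26 | (Z)-2-methylbut-2-en-1-ol | C/C=C(/C)CO | intermediate
27 | [(2R,3S)-2,3-dimethyloxiran-2-yl]methanol | OC[C@@]1(C)O[C@H]1C | intermediate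
28 | (2S,3S)-2,3-dimethyloxirane-2-carbaldehyde | O=C[C@@]1(C)O[C@H]1C | intermediate
29 | (2S,3S)-2,3-dimethyloxirane-2-carboxylic acid | OC(=O)[C@@]1(C)O[C@H]1C | intermediate
30 | (2S,3S)-2,3-dimethyloxirane-2-carboxylic 2,4,6-trichlorobenzoic anhydride | O=C(OC(=O)c1c(Cl)cc(Cl)cc1Cl)[C@@]1(C)O[C@H]1C | intermediate
31 | CNP0300602.1 | C=C1C[C@@H](OC(=O)[C@@]2(C)O[C@H]2C)[C@@H](C(C)C)[C@@H]2[C@@H](C(C)=O)[C@@H](OC(=O)/C(C)=C\C)C[C@@H]12 | target

**Step count**

Total steps: 17. Longest linear sequence: 14 steps (steps 1 to 13 and step 17, from enone 1). The epoxy acid branch (steps 14 to 16, from angelic acid 22) joins at step 17.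

**Steps most likely to fail**

Step 9 (key step). The alkoxide oxygen may add in a 5-endo sense to C7 and expel the benzyl oxide. Enolate 17 may lose its β-ether. The rearrangement may also be slow because of the strain of the doubly trans nine-membered ring, which would leave time for both side reactions. The fallback separates the two events and avoids a potassium alkoxide. It sets out from 14: heating in degassed toluene (sealed, base-washed tube, about 180 °C) should bring about the neutral thermal oxy-Cope ring expansion, and tautomerisation of the enol gives the cyclononenedione F1. Catalytic DBU or Cs2CO3 in MeCN should then close C5–C9 by base-catalysed transannular Michael addition and equilibrate C9 and C6. This returns to the route at 19.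

Step 10. The ylide may also methylenate the C6 acetyl group, or enolise it and trigger β-elimination of the C7 ether. The fallback protects the acetyl group as the enol ether that the cascade itself generates. It sets out from 14: the cascade of step 9 is run as before, but enolate 17 is trapped with Et3SiCl at −78 °C to give the cis-fused triethylsilyl enol ether F2. DBU in toluene epimerises C9 to the trans-fused enol ether F3. Ph3P=CH2 then methylenates the only free carbonyl to give F4. Mild hydrolysis (AcOH/THF/H2O, 0 °C) with protonation of C6 anti to the C7 ether, followed if needed by a DBU equilibration, returns to the route at 20.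

Step 8. The lactolate may open before the quench and take up a second methyllithium, or the reagent may add to C7 and displace the benzyl oxide. The fallback uses an amide whose tetrahedral adduct cannot collapse early. It sets out from 12: Me(MeO)NH·HCl and Me3Al in CH2Cl2 open the lactone to the hydroxy Weinreb amide F5, and MeMgBr (3 equiv, THF, 0 °C) converts it into the methyl ketone. This returns to the route at 14.

Further compounds
F1 | step 9 | 6-acetyl-4-isopropyl-7-(4-methoxybenzyloxy)-3-(tert-butyldimethylsilyloxy)cyclonon-5-en-1-one with a trans ring double bond (target numbering) | O=C1CC[C@H](OCc2ccc(OC)cc2)/C(C(C)=O)=C/[C@H](C(C)C)[C@H](O[Si](C)(C)C(C)(C)C)C1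
F2 | step 10 | cis-fused (5αH,9αH) bicyclic C1 ketone with the C6 acetyl group as its triethylsilyl enol ether | O=C1C[C@@H](O[Si](C)(C)C(C)(C)C)[C@@H](C(C)C)[C@@H]2C(=C(C)O[Si](CC)(CC)CC)[C@@H](OCc3ccc(OC)cc3)C[C@H]12
F3 | step 10 | trans-fused (5αH,9βH) isomer of F2 | O=C1C[C@@H](O[Si](C)(C)C(C)(C)C)[C@@H](C(C)C)[C@@H]2C(=C(C)O[Si](CC)(CC)CC)[C@@H](OCc3ccc(OC)cc3)C[C@@H]12
F4 | step 10 | 1-methylidene derivative of F3 | C=C1C[C@@H](O[Si](C)(C)C(C)(C)C)[C@@H](C(C)C)[C@@H]2C(=C(C)O[Si](CC)(CC)CC)[C@@H](OCc3ccc(OC)cc3)C[C@@H]12
F5 | step 8 | (E)-N-methoxy-N-methyl-3-(4-methoxybenzyloxy)-2-[1β-hydroxy-1α-vinyl-3α-(tert-butyldimethylsilyloxy)-4α-isopropylcyclopentan-5β-yl]acrylamide | C=C[C@@]1(O)C[C@@H](O[Si](C)(C)C(C)(C)C)[C@@H](C(C)C)[C@@H]1/C(=C\OCc2ccc(OC)cc2)C(=O)N(C)OC
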